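## The problem

Sanggenol A is a (2S)-flavanone. Ring A (5,7-dihydroxy, phloroglucinol-derived) is fused through C4a and C8a to the pyranone ring C, and ring B, a 2',4'-dihydroxyphenyl group with an (E)-geranyl chain at C3', is attached at C2. C2 is the only stereocentre: it is benzylic, bonded to O1 and β to the C4 ketone, and no second centre exists to relay from, so it must come from a reagent or catalyst. Base opens ring C by retro-oxa-Michael reaction to an achiral open-chain enone, so C2 is best set late and then exposed to nothing harsher than mild acid. The geranyl chain has two trisubstituted alkenes and sits between two phenols on ring B; acid strong enough to protonate the C2''=C3'' alkene closes a chroman onto O2' or O4'. This rules out hydrogenolysis, BBr3 and electrophilic oxidants, and means the four phenols need base-stable groups that come off gently. Ring B carries four contiguous substituents (C1' to C4') with the chain between the two oxygens, a position that direct electrophilic geranylation of a resorcinol does not select. The enabling feature is that ring C contains only three carbons: the C4 carbonyl is bonded to C4a and to C3, and O1 sits on the neighbouring carbon C8a. Ring C is therefore one carbonyl unit plus the two carbons of an alkyne, stitched between an ortho-iodophenol (C4a–I, C8a–OH) and an ethynyl group on C1' of ring B. The resulting flavone is flat and has nothing to racemise under forcing coupling conditions, and its C2=C3 bond is the only conjugated alkene, so a chiral hydride catalyst can address C2 and leave the geranyl alkenes alone.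

## Retrosynthesis

**Target 18 to protected flavanone 17.** The four aryl O–CH2 acetal bonds are cut, giving the tetrakis(methoxymethyl) ether 17. Methoxymethyl ethers are preferred to benzyl ethers (hydrogenolysis would saturate the chain) and to methyl ethers (their cleavage needs Lewis acids that cyclise the chain). They also direct the metalation used on ring B and tolerate hot amine, organolithium, fluoride and hydride. The forward reaction must hydrolyse four acetals without protonating an alkene or opening ring C.

**Flavanone 17 to flavone 15.** The C2–H and C3–H bonds are cut, so the stereocentre disappears and the precursor is the flat flavone 15. The neighbouring cut at O1–C2 (oxa-Michael closure of an open-chain enone) would need an enantioselective and reversible cyclisation on a substrate with a second phenol near the enone. The forward step here only requires face-selective hydride delivery to C2 by a chiral bisphosphine-ligated copper hydride. The product is held as silyl enol ether 16, which cannot ring-open, until a neutral work-up.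

**Flavone 15 to iodophenol 3, alkyne 11 and carbon monoxide 12.** Three bonds are cut at once: C4a–C4, C4–C3 and O1–C2. This is the key disconnection; it passes through ynone 13 and enaminone 14, neither of which is isolated. Classical ring C constructions close a 1,3-diketone with strong acid or oxidise an open-chain enone with iodine or selenium reagents. The first would strip the acetals and cyclise the chain; the second would attack the geranyl alkenes. The carbonylative route needs only a palladium catalyst, a secondary amine and heat. It divides the molecule into two aromatic pieces of similar size plus a one-carbon gas. The forward reaction has to insert 12 before the alkyne couples and has to close ring C in the six-membered sense.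

**Iodophenol 3 to phenol 2 and phloroglucinol 1.** The C–I bond is cut first, then two O–CH2 bonds. Because 1 is threefold symmetric, only one bis-ether 2 exists, and in 2 the two positions ortho to the free hydroxyl are equivalent. The iodination therefore has one regiochemical question: ortho to OH, or para to OH between the two acetals.

**Alkyne 11 to silylalkyne 10, then to arene 7 and geranyl bromide 8.** The C–Si bond is cut, then the C3'–C1'' bond between ring B and the chain. The chain goes on last, by metalation of 7 to aryllithium 9 at the single position flanked by two acetal oxygens, so the regiochemistry is unambiguous. The neighbouring order (chain first, then a second metalation and a one-carbon homologation) would expose the benzylic, allylic CH2 of the chain to alkyllithium. The silyl cap keeps the alkyne terminus from being deprotonated in this step.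

**Arene 7 to iodide 5, ethynyltriisopropylsilane 6 and 4-iodoresorcinol 4.** The aryl–alkynyl bond is cut, then two O–CH2 bonds. The iodine of commercial 4 already marks C1', so no regiochemical decision is left on ring B except the metalation above.

## Roads not taken

Alternative 1: Ring B by Diels–Alder benzannulation. The cut is at C1'–C2' and C5'–C6' of ring B. In the forward sense, diene A2 (2-geranyl-1-methoxy-1,3-bis(trimethylsilyloxy)buta-1,3-diene) adds to ethyl propiolate A3 and loses methanol on acidic work-up to give ethyl 3-geranyl-2,4-dihydroxybenzoate A1.
- Merits: the chain is attached at an enolate carbon before the ring exists, so its position between the two oxygens is fixed by construction. No organolithium is needed, and the cycloaddition regiochemistry (nucleophilic CH2 terminus onto the propiolate β-carbon) is dependable.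
- Weak points: it solves ring B only. A1 must still be protected, reduced and homologated before it can meet ring A, and the route says nothing about ring C or C2. The diene itself costs an alkylation and two silylations.
- Comparison: on regiochemical certainty for ring B this road is better than the chosen plan, and it avoids a cryogenic step. Against that, the chosen plan reaches the same pattern with one metalation at a site flanked by two directing groups and delivers the ethynyl group of 11 directly, several operations sooner.

Alternative 2: Enantioselective carbenoid C–H insertion. The cut is at C2–C3. Diazoketone A5 is decomposed by the appropriate enantiomer of Rh2(PTTL)4, dirhodium tetrakis(N-phthaloyl-tert-leucinate), and the carbenoid inserts into one benzylic C–H bond of the aryl benzyl ether to give the protected flavanone A4.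
- Merits: ring C closes and C2 is set in one step under neutral conditions; the fragments are joined by a simple ether bond; no late reduction is needed.
- Weak points: an acceptor-only carbenoid is a strong electrophile and the chain offers two electron-rich alkenes for cyclopropanation. The ether oxygen lies five atoms from the carbenoid carbon, so oxonium ylide formation and a [1,2]-benzyl shift to a benzofuranone compete with the six-membered insertion. Six-ring insertion is also the less favoured mode, and enantiocontrol with such carbenoids is not dependable. A5 further requires a diazoketone from a hindered, trioxygenated benzoic acid and a second protecting-group type on ring A.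
- Comparison: if the insertion were clean this road would have the shorter endgame, since no separate stereo-setting step is needed. The chosen plan offsets this with close precedent for every bond-forming event and a chemoselectivity problem (conjugated versus isolated alkenes) that favours the desired outcome.

Alternative 3: Ring C closed at the aryl ether bond. The cut is at O1–C8a. Under CuI, 1,10-phenanthroline and Cs2CO3, the C2 hydroxyl of syn-diol A7 displaces bromide at C8a to give the (2S,4R)-trans-flavan-4-ol A6. Oxidation at C4 and deprotection would follow.
- Merits: C2 is set in an open chain by well-understood asymmetric carbonyl chemistry and is carried through with retention because its C–O bond is never broken. The C4 hydroxyl cannot compete, since it would form a four-membered ring. No pressurised gas is used.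
- Weak points: the aryl bromide carries two oxygen donors and is a poor partner for oxidative addition to copper, and the nucleophile is a hindered secondary benzylic alkoxide, so hot carbonate for long times is likely, with benzylic elimination as the side path. Two stereocentres must be made although one is later destroyed, and the count is higher (fragment union, diastereoselective reduction, etherification, oxidation, deprotection).
- Comparison: in stereochemical reliability at C2 this road is arguably stronger than a conjugate reduction of a hindered flavone. The chosen plan compensates with a shorter, more convergent sequence and an intermediate, 15, that has no stereocentre to lose before the last two steps.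

Key step: step 7

Assumption: phloroglucinol, 4-iodoresorcinol, ethynyltriisopropylsilane, (E)-geranyl bromide and carbon monoxide are bought.

Assumption: (S)-DTBM-SEGPHOS is written in step 8 on the expectation that it directs hydride to the C2 face that leads to the 2S product; if a pilot reduction of a simple flavone shows the opposite sense, the (R) ligand is used instead with no other change.

## Route

Step 1
Reactants: 1 phloroglucinol
Product: 2 3,5-bis(methoxymethoxy)phenol
Conditions: MOMCl (2.0 equiv), i-Pr2NEt, CH2Cl2–DMF, 0 °C → rt; chromatography
Reagents that add atoms: chloromethyl methyl ether, COCCl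
Why: O-Alkylation of the phenoxide (Williamson-type methoxymethyl ether formation); the three hydroxyls are equivalent, so only one bis-ether can form and it should be separable from the mono- and tris-ethers, which are recycled.

Step 2
Reactants: 2 3,5-bis(methoxymethoxy)phenol
Product: 3 2-iodo-3,5-bis(methoxymethoxy)phenol
Conditions: NIS (1.0 equiv), CH2Cl2, −40 → 0 °C, dark
Reagents that add atoms: N-iodosuccinimide, O=C1CCC(=O)N1I
Why: Electrophilic aromatic iodination of a ring activated by three oxygens. The two equivalent positions ortho to the free hydroxyl should be favoured over C4 by statistics, by hydrogen-bonded delivery of the reagent in a non-polar solvent and by the two flanking acetal chains at C4; neutral conditions spare the acetals.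

Step 3
Reactants: 4 4-iodoresorcinol
Product: 5 1-iodo-2,4-bis(methoxymethoxy)benzene
Conditions: MOMCl (2.5 equiv), i-Pr2NEt, CH2Cl2, 0 °C → rt
Reagents that add atoms: chloromethyl methyl ether, COCCl
Why: Exhaustive O-alkylation of both phenols (methoxymethyl ether formation); the acetals later direct the metalation and withstand every basic step up to the final deprotection.

Step 4
Reactants: 5 1-iodo-2,4-bis(methoxymethoxy)benzene; 6 ethynyltriisopropylsilane
Product: 7 {[2,4-bis(methoxymethoxy)phenyl]ethynyl}triisopropylsilane
Conditions: PdCl2(PPh3)2 (2 mol %), CuI (4 mol %), Et3N, THF, rt → 50 °C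
Reagents that add atoms: none
Why: Sonogashira coupling of an aryl iodide with a terminal alkyne (oxidative addition to zerovalent palladium, transmetalation from the copper acetylide, reductive elimination); the bulky silyl group caps the alkyne terminus for step 5.

Step 5
Reactants: 7 {[2,4-bis(methoxymethoxy)phenyl]ethynyl}triisopropylsilane; 8 geranyl bromide
Product: 10 {[3-geranyl-2,4-bis(methoxymethoxy)phenyl]ethynyl}triisopropylsilane, via aryllithium 9 (not isolated)
Conditions: s-BuLi (1.1 equiv), THF, −78 °C; CuBr·SMe2 (0.2 equiv); 8, −78 °C → rt
Reagents that add atoms: none
Why: Directed ortho-metalation removes the one ring proton flanked by two chelating acetal oxygens (C3), and copper-catalysed allylic substitution of the aryllithium on geranyl bromide follows. Attack at the unsubstituted α-carbon should give the linear chain with the E alkene untouched, because the γ-carbon is fully substituted. The triisopropylsilyl group shields the alkyne, and the benzylic, allylic CH2 appears only after the base is consumed.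

Step 6
Reactants: 10 {[3-geranyl-2,4-bis(methoxymethoxy)phenyl]ethynyl}triisopropylsilane
Product: 11 1-ethynyl-3-geranyl-2,4-bis(methoxymethoxy)benzene
Conditions: Bu4NF (1.2 equiv), THF, 0 °C → rt
Reagents that add atoms: none
Why: Fluoride-induced protodesilylation of an alkynylsilane; acetals and isolated alkenes are inert to fluoride.

Step 7
Reactants: 3 2-iodo-3,5-bis(methoxymethoxy)phenol; 11 1-ethynyl-3-geranyl-2,4-bis(methoxymethoxy)benzene; 12 carbon monoxide
Product: 15 3'-geranyl-5,7,2',4'-tetrakis(methoxymethoxy)flavone, via ortho-hydroxyaryl ynone 13 (not isolated), via enaminone 14 (not isolated)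
Conditions: PdCl2(PPh3)2 (5 mol %), CO (20 bar), Et2NH, 120 °C, autoclave
Reagents that add atoms: none
Why: Carbonylative Sonogashira coupling with in situ annulation, the known route from ortho-iodophenols and terminal arylalkynes to flavones in a secondary amine. PdCl2(PPh3)2 is reduced in the amine to zerovalent palladium, which inserts into the C–I bond of 3; CO (12) then inserts to give an aroylpalladium iodide (forming C4a–C4), the amine-assisted acetylide of 11 displaces iodide, and reductive elimination forms C4–C3 and releases ynone 13. Diethylamine adds to the β-carbon of 13 to give enaminone 14, and the ortho-phenoxide attacks the same carbon (the future C2) and expels the amine, so ring C closes in a net 6-endo-dig sense (a 6-endo-trig addition–elimination on 14) with formation of O1–C2. No stereocentre is created, and the flat product 15 has nothing to racemise at 120 °C. Three selectivities are needed: carbonylation before alkynylation, which the CO pressure and the absence of a copper co-catalyst favour over direct coupling to a benzofuran; alkynylation of the aroylpalladium species before its capture by the amine, which the two ortho substituents (OH and OMOM) favour by shielding the acyl carbon; and six- over five-membered closure, which the enaminone pathway secures because only its β-carbon is electrophilic, so the 5-exo route to an aurone is shut. The acetals, the free phenol and the isolated trisubstituted alkenes of the chain should be inert to amine, CO and palladium under these conditions.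

Step 8
Reactants: 15 3'-geranyl-5,7,2',4'-tetrakis(methoxymethoxy)flavone
Product: 17 (2S)-3'-geranyl-5,7,2',4'-tetrakis(methoxymethoxy)flavanone, via silyl enol ether 16 (not isolated)
Conditions: Cu(OAc)2·H2O (5 mol %), (S)-DTBM-SEGPHOS (5.5 mol %), (EtO)2MeSiH (3 equiv), toluene, 0 °C → rt; then AcOH, THF–H2O, 0 °C
Reagents that add atoms: none
Why: Copper hydride-catalysed asymmetric conjugate reduction, known for β,β-disubstituted enones and chromones. The bisphosphine-ligated copper hydride delivers hydride to one face of C2, the ligand alone fixing the 2S configuration, and the copper enolate is silylated to 16, which cannot ring-open and so holds the new centre until buffered hydrolysis. The isolated geranyl alkenes are not hydrocuprated, and no protic additive is used, so the ketone is not exposed to hydride.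

Step 9
Reactants: 17 (2S)-3'-geranyl-5,7,2',4'-tetrakis(methoxymethoxy)flavanone
Product: 18 sanggenol A
Conditions: HCl (3 M aq.), MeOH, 40 °C, monitored; NaHCO3 quench
Reagents that add atoms: none
Why: Acid-catalysed acetal cleavage (transacetalisation to dimethoxymethane in methanol). Oxocarbenium formation from an aryl methoxymethyl ether is much faster than protonation of a trisubstituted alkene in dilute acid at this temperature, so the chain and C2 should survive if the reaction is stopped at full conversion.

## Compound list

1 | phloroglucinol (benzene-1,3,5-triol) | Oc1cc(O)cc(O)c1 | starting material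
2 | 3,5-bis(methoxymethoxy)phenol | COCOc1cc(O)cc(OCOC)c1 | intermediate
3 | 2-iodo-3,5-bis(methoxymethoxy)phenol | Oc1cc(OCOC)cc(OCOC)c1I | intermediate
4 | 4-iodoresorcinol (4-iodobenzene-1,3-diol) | Oc1ccc(I)c(O)c1 | starting material
5 | 1-iodo-2,4-bis(methoxymethoxy)benzene | COCOc1ccc(I)c(OCOC)c1 | intermediate
6 | ethynyltriisopropylsilane | C#C[Si](C(C)C)(C(C)C)C(C)C | starting material
7 | {[2,4-bis(methoxymethoxy)phenyl]ethynyl}triisopropylsilane | COCOc1ccc(C#C[Si](C(C)C)(C(C)C)C(C)C)c(OCOC)c1 | intermediate
8 | geranyl bromide, (2E)-1-bromo-3,7-dimethylocta-2,6-diene | CC(C)=CCC/C(C)=C/CBr | starting material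
9 | {2,6-bis(methoxymethoxy)-3-[(triisopropylsilyl)ethynyl]phenyl}lithium | COCOc1ccc(C#C[Si](C(C)C)(C(C)C)C(C)C)c(OCOC)c1[Li] | intermediate
10 | {[3-geranyl-2,4-bis(methoxymethoxy)phenyl]ethynyl}triisopropylsilane (geranyl = (2E)-3,7-dimethylocta-2,6-dien-1-yl) | CC(C)=CCC/C(C)=C/Cc1c(OCOC)ccc(C#C[Si](C(C)C)(C(C)C)C(C)C)c1OCOC | intermediate
11 | 1-ethynyl-3-geranyl-2,4-bis(methoxymethoxy)benzene | CC(C)=CCC/C(C)=C/Cc1c(OCOC)ccc(C#C)c1OCOC | intermediate
12 | carbon monoxide | [C-]#[O+] | starting material
13 | 1-[2-hydroxy-4,6-bis(methoxymethoxy)phenyl]-3-[3-geranyl-2,4-bis(methoxymethoxy)phenyl]prop-2-yn-1-one | CC(C)=CCC/C(C)=C/Cc1c(OCOC)ccc(C#CC(=O)c2c(O)cc(OCOC)cc2OCOC)c1OCOC | intermediate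
14 | 3-(diethylamino)-1-[2-hydroxy-4,6-bis(methoxymethoxy)phenyl]-3-[3-geranyl-2,4-bis(methoxymethoxy)phenyl]prop-2-en-1-one (enamine geometry not defined) | CC(C)=CCC/C(C)=C/Cc1c(OCOC)ccc(C(=CC(=O)c2c(O)cc(OCOC)cc2OCOC)N(CC)CC)c1OCOC | intermediate
15 | 3'-geranyl-5,7,2',4'-tetrakis(methoxymethoxy)flavone | CC(C)=CCC/C(C)=C/Cc1c(OCOC)ccc(-c2cc(=O)c3c(OCOC)cc(OCOC)cc3o2)c1OCOC | intermediate
16 | (2S)-4-[diethoxy(methyl)silyloxy]-2-[3-geranyl-2,4-bis(methoxymethoxy)phenyl]-5,7-bis(methoxymethoxy)-2H-chromene | CC(C)=CCC/C(C)=C/Cc1c(OCOC)ccc([C@@H]2C=C(O[Si](C)(OCC)OCC)c3c(OCOC)cc(OCOC)cc3O2)c1OCOC | intermediate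
17 | (2S)-3'-geranyl-5,7,2',4'-tetrakis(methoxymethoxy)flavanone | CC(C)=CCC/C(C)=C/Cc1c(OCOC)ccc([C@@H]2CC(=O)c3c(OCOC)cc(OCOC)cc3O2)c1OCOC | intermediate
18 | sanggenol A, (2S)-3'-geranyl-5,7,2',4'-tetrahydroxyflavanone | CC(C)=CCC/C(C)=C/Cc1c(O)ccc([C@@H]2CC(=O)c3c(O)cc(O)cc3O2)c1O | target

## Step count and risks

Total step count: 9. Longest linear sequence: 7 steps (steps 3, 4, 5, 6, 7, 8, 9); steps 1 and 2 form the two-step side branch to 3.

**Step 7 (key step).**
- What may go wrong: coupling without CO insertion (direct alkynylation followed by cyclisation to a benzofuran), capture of the aroylpalladium species by the amine solvent, or slow oxidative addition into a C–I bond flanked by two oxygen substituents on an electron-rich ring, with hydrodeiodination taking over.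
- Fallback: it sets out from phenol 2 and alkyne 11 and assembles the same ynone stepwise. Magnesium-mediated ortho-formylation of 2 (MgCl2, Et3N, paraformaldehyde) gives 2-hydroxy-4,6-bis(methoxymethoxy)benzaldehyde F1. Addition of the bromomagnesium acetylide of 11 (EtMgBr, THF, excess to cover the phenol) gives racemic 1-[2-hydroxy-4,6-bis(methoxymethoxy)phenyl]-3-[3-geranyl-2,4-bis(methoxymethoxy)phenyl]prop-2-yn-1-ol F2. Oxidation with MnO2 returns to the route at ynone 13, now isolated, which is closed to 15 by warming in Et2NH–EtOH.

**Step 8.**
- What may go wrong: sluggish hydride transfer to a vinylogous ester deactivated by four oxygen donors and crowded by the ortho-substituted ring B, giving incomplete conversion, weak facial selectivity or some 1,2-reduction.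
- Fallback: it sets out from 15. Conjugate reduction with LiBH(s-Bu)3 in THF at −78 °C gives racemic 3'-geranyl-5,7,2',4'-tetrakis(methoxymethoxy)flavanone F3. Kinetic resolution by asymmetric transfer hydrogenation (RuCl(p-cymene)[(R,R)-TsDPEN] or its enantiomer, HCO2H–Et3N) should consume the 2R ketone as the cis-alcohol (2R,4R)-3'-geranyl-5,7,2',4'-tetrakis(methoxymethoxy)flavan-4-ol F4 and leave the 2S ketone. The route is rejoined at 17, at the cost of half the material.

**Step 2.**
- What may go wrong: poor regioselectivity (iodination at C4, para to the hydroxyl and between the two acetals) and over-iodination of a very electron-rich ring.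
- Fallback: it sets out from 2 and replaces electrophilic substitution by directed metalation. Carbamoylation (ClC(O)NEt2, NaH, THF) gives 3,5-bis(methoxymethoxy)phenyl N,N-diethylcarbamate F5. Lithiation next to the carbamate (s-BuLi, TMEDA, THF, −78 °C) and quenching with I2 gives 2-iodo-3,5-bis(methoxymethoxy)phenyl N,N-diethylcarbamate F6. Reductive cleavage of the carbamate with Cp2Zr(H)Cl in THF returns to the route at 3.

**Step 5.**
- What may go wrong: addition of the alkyllithium across the silylalkyne, metalation at a ring position other than C3, or γ-attack on the allylic bromide with loss of the linear E chain.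
- Fallback: it sets out from geranyl bromide 8 and reverses the order of events. Purchased 1,3-bis(methoxymethoxy)benzene F7 is lithiated between its acetals (n-BuLi, THF, 0 °C) and alkylated with 8 in the presence of CuBr·SMe2 to give 2-geranyl-1,3-bis(methoxymethoxy)benzene F8. A second ortho-lithiation (s-BuLi, TMEDA, −78 °C, kept cold so that ring metalation outruns benzylic deprotonation) and DMF give 3-geranyl-2,4-bis(methoxymethoxy)benzaldehyde F9. Seyferth–Gilbert homologation with dimethyl (1-diazo-2-oxopropyl)phosphonate and K2CO3 in MeOH returns to the route at 11.

**Step 9.**
- What may go wrong: acid-catalysed addition of the freed 2'- or 4'-hydroxyl to the neighbouring alkene (chroman formation) and erosion of the C2 configuration through reversible opening of ring C.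
- Fallback: it sets out from 17 and avoids protic acid. Trimethylsilyl triflate with 2,2'-bipyridyl in MeCN at 0 °C should exchange each aryl acetal for a silyl ether, giving (2S)-3'-geranyl-5,7,2',4'-tetrakis(trimethylsilyloxy)flavanone F10. Addition of water hydrolyses the silyl ethers and returns to the route at 18.

## Further compounds

F1 | step 7 | 2-hydroxy-4,6-bis(methoxymethoxy)benzaldehyde | O=Cc1c(O)cc(OCOC)cc1OCOC
F2 | step 7 | 1-[2-hydroxy-4,6-bis(methoxymethoxy)phenyl]-3-[3-geranyl-2,4-bis(methoxymethoxy)phenyl]prop-2-yn-1-ol (racemic) | CC(C)=CCC/C(C)=C/Cc1c(OCOC)ccc(C#CC(O)c2c(O)cc(OCOC)cc2OCOC)c1OCOC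
F3 | step 8 | 3'-geranyl-5,7,2',4'-tetrakis(methoxymethoxy)flavanone (racemic) | CC(C)=CCC/C(C)=C/Cc1c(OCOC)ccc(C2CC(=O)c3c(OCOC)cc(OCOC)cc3O2)c1OCOC
F4 | step 8 | (2R,4R)-3'-geranyl-5,7,2',4'-tetrakis(methoxymethoxy)flavan-4-ol (2,4-cis) | CC(C)=CCC/C(C)=C/Cc1c(OCOC)ccc([C@H]2C[C@@H](O)c3c(OCOC)cc(OCOC)cc3O2)c1OCOC
F5 | step 2 | 3,5-bis(methoxymethoxy)phenyl N,N-diethylcarbamate | CCN(CC)C(=O)Oc1cc(OCOC)cc(OCOC)c1
F6 | step 2 | 2-iodo-3,5-bis(methoxymethoxy)phenyl N,N-diethylcarbamate | CCN(CC)C(=O)Oc1cc(OCOC)cc(OCOC)c1I
F7 | step 5 | 1,3-bis(methoxymethoxy)benzene | COCOc1cccc(OCOC)c1
F8 | step 5 | 2-geranyl-1,3-bis(methoxymethoxy)benzene | CC(C)=CCC/C(C)=C/Cc1c(OCOC)cccc1OCOC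
F9 | step 5 | 3-geranyl-2,4-bis(methoxymethoxy)benzaldehyde | CC(C)=CCC/C(C)=C/Cc1c(OCOC)ccc(C=O)c1OCOC
F10 | step 9 | (2S)-3'-geranyl-5,7,2',4'-tetrakis(trimethylsilyloxy)flavanone | CC(C)=CCC/C(C)=C/Cc1c(O[Si](C)(C)C)ccc([C@@H]2CC(=O)c3c(O[Si](C)(C)C)cc(O[Si](C)(C)C)cc3O2)c1O[Si](C)(C)C
A1 | alternative 1 | ethyl 3-geranyl-2,4-dihydroxybenzoate | CCOC(=O)c1ccc(O)c(C/C=C(\C)CCC=C(C)C)c1O
A2 | alternative 1 | 2-geranyl-1-methoxy-1,3-bis(trimethylsilyloxy)buta-1,3-diene (ketene acetal geometry not defined) | COC(O[Si](C)(C)C)=C(C/C=C(\C)CCC=C(C)C)C(=C)O[Si](C)(C)C
A3 | alternative 1 | ethyl propiolate | C#CC(=O)OCC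
A4 | alternative 2 | (2S)-3'-geranyl-2',4'-bis(methoxymethoxy)-5,7-bis(triisopropylsilyloxy)flavanone | CC(C)=CCC/C(C)=C/Cc1c(OCOC)ccc([C@@H]2CC(=O)c3c(O[Si](C(C)C)(C(C)C)C(C)C)cc(O[Si](C(C)C)(C(C)C)C(C)C)cc3O2)c1OCOC
A5 | alternative 2 | 2-diazo-1-{2-[3-geranyl-2,4-bis(methoxymethoxy)benzyloxy]-4,6-bis(triisopropylsilyloxy)phenyl}ethan-1-one | CC(C)=CCC/C(C)=C/Cc1c(OCOC)ccc(COc2cc(O[Si](C(C)C)(C(C)C)C(C)C)cc(O[Si](C(C)C)(C(C)C)C(C)C)c2C(=O)C=[N+]=[N-])c1OCOC
A6 | alternative 3 | (2S,4R)-3'-geranyl-5,7,2',4'-tetrakis(methoxymethoxy)flavan-4-ol (2,4-trans) | CC(C)=CCC/C(C)=C/Cc1c(OCOC)ccc([C@@H]2C[C@@H](O)c3c(OCOC)cc(OCOC)cc3O2)c1OCOC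
A7 | alternative 3 | (1R,3S)-1-[2-bromo-4,6-bis(methoxymethoxy)phenyl]-3-[3-geranyl-2,4-bis(methoxymethoxy)phenyl]propane-1,3-diol (syn) | CC(C)=CCC/C(C)=C/Cc1c(OCOC)ccc([C@@H](O)C[C@@H](O)c2c(OCOC)cc(OCOC)cc2Br)c1OCOC
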